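Late in the spring run, between 15.0 min and 30.0 min, starting material falls from 80.2% to 63.4%, and I ask what the target does meanwhile.

| flask | starting material | second substrate | partner | precatalyst | remark | time |
|---|---|---|---|---|---|---|
| midnight | 0.30 M | 2 equiv | 0.80 equiv | 0.19 mol% | run made earlier |  |
| winter | 0.30 M | 2 equiv | 0.54 equiv | 0.19 mol% | run made earlier |  |
| spring | 0.30 M | 2 equiv | 1.2 equiv | 0.19 mol% | run made earlier |  |
| cedar | 0.30 M | 2.00 equiv | 0.800 equiv | 0.19 mol% | one stirred flow tank at steady state, fed with the mixture as stated, mean residence time 25 min |  |
| alder | 0.30 M (fed, over 20.0 min) | 2.00 equiv | 0.800 equiv | 0.19 mol% | a stirred flask in which starting material is dosed at a steady rate over 20.0 min without added volume, worked up at 25 min | 25 min |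
| ash | 0.30 M | 2.00 equiv | 0.800 equiv | 0.19 mol% | a closed flask charged with all of it at once and left for 25 min | 25 min |
| elm | 0.30 M | 2.00 equiv | 0.800 equiv (fed, over 20.0 min) | 0.19 mol% | a stirred flask in which partner is dosed at a steady rate over 20.0 min without added volume, worked up at 25 min | 25 min |

| run | time / min | target / % | starting material / % |
|---|---|---|---|
| midnight | 2.50 | 1.0 | 98.2 |
| midnight | 5.00 | 3.5 | 96.4 |
| midnight | 8.00 | 7.5 | 92.7 |
| midnight | 10.0 | 9.6 | 90.0 |
| midnight | 12.0 | 10.3 | 88.7 |
| midnight | 15.0 | 13.3 | 87.1 |
| winter | 2.00 | 1.6 | 98.9 |
| winter | 6.00 | 3.4 | 96.7 |
| winter | 10.0 | 6.7 | 93.8 |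
| winter | 15.0 | 9.7 | 90.5 |
| winter | 25.0 | 15.3 | 85.8 |
| winter | 30.0 | 16.5 | 82.3 |
| spring | 2.00 | 1.8 | 99.0 |
| spring | 6.00 | 7.9 | 91.8 |
| spring | 10.0 | 13.3 | 86.3 |
| spring | 15.0 | 20.0 | 80.2 |
| spring | 25.0 | 31.9 | 68.2 |
| spring | 30.0 | 36.5 | 63.4 |

(readings scatter by 0.5 percentage points)

- the set-up with the highest amount of target at the outlet or at the end, in percent of the starting material put in ("none" if the first two lie within 2 percentage points) (cedar / alder / ash / elm / none)
- amount of target at the outlet or at the end, in percent of the starting material put in, cedar
- amount of target at the outlet or at the end, in percent of the starting material put in, alder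
- amount of target at the outlet or at the end, in percent of the starting material put in, ash
- amount of target at the outlet or at the end, in percent of the starting material put in, elm

- the stated concentrations are those of everything mixed, before any reaction; amounts are the same in each set-up
- steps that have been proposed: starting material + free catalyst <-> catalyst intermediate A; partner + catalyst intermediate A -> free catalyst + target; second substrate + free catalyst <-> catalyst intermediate B; partner + catalyst intermediate B -> free catalyst + second product; precatalyst <-> free catalyst
- the feed brings no volume worth counting
- the earlier runs were made in a closed, stirred flask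

The proposed steps send partner through catalyst intermediate A to target, and through catalyst intermediate B to second product. Over the spring run, the partner still present turns into target at 0.0121 min⁻¹. This share per minute is my partner clock, a pseudo-first-order constant.

First doubt: the rate may follow starting material too, and then the late stretch should read slower. But the stretch up to 15.0 min reads 0.0122 min⁻¹, and the late stretch reads 0.0120 min⁻¹, about the same. I guess that the catalyst sits mostly as catalyst intermediate A, the resting state.

Second doubt: one run says little about partner. But the winter run, with 0.54 equiv, reads 0.0122 min⁻¹, about the spring value. The midnight run, with 0.80 equiv, reads 0.0121 min⁻¹, also about the spring value.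

Third doubt: no reading shows second product, so partner lost that way hides inside the clock. I cannot compute this away, so I carry it as a risk.

Now I compare rates. Ash starts at the full partner charge and drifts down, and my clock gives 20.9%. Cedar works at its outlet partner level throughout, so my clock gives 18.6%, less than for ash. Elm has its partner arrive over 20.0 min, so my clock gives 13.1%, less than for cedar. Alder I do not reckon: it begins without starting material, and the earlier runs begin with it.

The forecast names ash, with cedar 19%, alder 18.5%, ash 21.5% and elm 14%, holding that “the catalyst is saturated as intermediate A, with little partner wasted”. Its ash is higher than mine, and so are its cedar and its elm.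

Ash gives 21.4%, cedar 18.2%, alder 17.5% and elm 14.2%, so ash is highest.

    starting material + free catalyst ⇌ catalyst intermediate A (K = 210 M⁻¹, k = 1200 M⁻¹ min⁻¹)
    partner + catalyst intermediate A → free catalyst + target (k = 27.0 M⁻¹ min⁻¹)
    second substrate + free catalyst ⇌ catalyst intermediate B (K = 7.90 M⁻¹, k = 84.0 M⁻¹ min⁻¹)
    partner + catalyst intermediate B → free catalyst + second product (k = 570 M⁻¹ min⁻¹)
    precatalyst ⇌ free catalyst (K = 0.470, k = 0.850 min⁻¹)

In ash, catalyst intermediate A holds 88.7% of the catalyst at 25.0 min. Left until 1.5 h, the ash flask holds 46.8% target, less than the 53.0% the spring clock gives, with 15% of its partner left and second product at 0.0626 M.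

The runs are calculated on assumed constants.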